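**Strategy.** Ring C is disconnected across O1–C2 and C4–C4a. This pairs ring A as a C,O-bis-nucleophile (O1 and its ortho carbon C4a) with a cinnamoyl bis-electrophile (acyl C4, β-carbon C2). The key step joins both in one flask: an ortho-lithiated phenoxide acylates a cinnamic Weinreb amide, and the resulting 2'-hydroxychalcone closes by a catalyst-controlled asymmetric oxa-Michael addition that sets C2. The step exploits the local symmetry of ring A: O1 lies para to the geranyl-bearing C6, so both carbons ortho to O1 are equivalent, and with the oxygens on C5 and C7 masked as MOM ethers only O1 can cyclise. The precursors are an iodophenol and an enamide.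

Key step: step 8

Remark: the target SMILES is read as the (2S)-flavanone; the facial sense of cinchona thiourea catalysts on this unactivated 2'-hydroxychalcone cannot be predicted with confidence, so the quinidine-derived catalyst is written in step 8 and its quinine-derived pseudoenantiomer replaces it if O1 is delivered to the other face.

In the names below, geranyl = (2E)-3,7-dimethylocta-2,6-dien-1-yl and MOM = methoxymethyl.

Step 1
Reactants: 1 phloroglucinol (benzene-1,3,5-triol)
Product: 2 5-(triisopropylsilyloxy)benzene-1,3-diol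
Conditions: TIPSCl (1.0 equiv), imidazole, 1 in excess (3 equiv), DMF, 0 °C → rt
Reagents that add atoms: chlorotriisopropylsilane (TIPSCl), CC(C)[Si](Cl)(C(C)C)C(C)C
Why: Imidazole-mediated O-silylation of a C3-symmetric triol used in excess should stop largely at the mono-ether (statistical desymmetrisation, the bulky TIPS group slowing a second silylation), and the surplus water-soluble triol is washed out.

Step 2
Reactants: 2 5-(triisopropylsilyloxy)benzene-1,3-diol
Product: 3 [3,5-bis(methoxymethoxy)phenoxy]triisopropylsilane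
Conditions: MOMCl (2.5 equiv), i-Pr2NEt (3 equiv), CH2Cl2, 0 °C → rt
Reagents that add atoms: chloromethyl methyl ether (MOMCl), COCCl
Why: MOM ether formation (O-alkylation of the two remaining phenols under amine base) leaves the base-stable aryl TIPS ether untouched and installs the two ortho-directing groups needed next.

Step 3
Reactants: 3 [3,5-bis(methoxymethoxy)phenoxy]triisopropylsilane; 4 geranyl bromide ((2E)-1-bromo-3,7-dimethylocta-2,6-diene)
Product: 6 [4-geranyl-3,5-bis(methoxymethoxy)phenoxy]triisopropylsilane, via aryllithium 5 (not isolated)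
Conditions: n-BuLi (1.1 equiv), THF, 0 °C; CuBr·SMe2 (10 mol %), then 4, –78 °C → rt
Reagents that add atoms: none
Why: Directed ortho-metalation: the two MOM groups cooperatively direct n-BuLi to the single ring C–H between them while the bulky OTIPS group shields its own ortho positions, and copper-catalysed SN2 allylation of aryllithium 5 with geranyl bromide attaches the chain through its primary carbon with the E-alkene unchanged.

Step 4
Reactants: 6 [4-geranyl-3,5-bis(methoxymethoxy)phenoxy]triisopropylsilane
Product: 7 4-geranyl-3,5-bis(methoxymethoxy)phenol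
Conditions: TBAF (1.1 equiv), AcOH (1.1 equiv), THF, 0 °C
Reagents that add atoms: none
Why: Fluoride-mediated desilylation of the aryl silyl ether, buffered with acetic acid, frees only the oxygen para to the geranyl group and leaves the MOM acetals and both alkenes intact.

Step 5
Reactants: 7 4-geranyl-3,5-bis(methoxymethoxy)phenol
Product: 8 4-geranyl-2-iodo-3,5-bis(methoxymethoxy)phenol
Conditions: I2 (1.0 equiv), NaHCO3, THF/H2O, 0 °C
Reagents that add atoms: iodine, [I][I]
Why: Electrophilic aromatic iodination of the phenol/phenoxide, which is far more nucleophilic than the isolated trisubstituted alkenes; the para position is blocked by the geranyl group and the two ortho positions are equivalent, so one equivalent of iodine should give a single mono-iodide.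

Step 6
Reactants: 9 3,4-dihydroxy-5-methoxybenzaldehyde (5-hydroxyvanillin)
Product: 10 3-methoxy-4,5-bis(methoxymethoxy)benzaldehyde
Conditions: MOMCl (3 equiv), i-Pr2NEt (4 equiv), CH2Cl2, 0 °C → rt
Reagents that add atoms: chloromethyl methyl ether (MOMCl), COCCl
Why: MOM ether formation on both phenols under amine base; the aldehyde is inert to these conditions.

Step 7
Reactants: 10 3-methoxy-4,5-bis(methoxymethoxy)benzaldehyde
Product: 11 (2E)-N-methoxy-3-[3-methoxy-4,5-bis(methoxymethoxy)phenyl]-N-methylprop-2-enamide
Conditions: (EtO)2P(O)CH2C(O)N(OMe)Me, NaH, THF, 0 °C → rt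
Reagents that add atoms: diethyl [2-(methoxy(methyl)amino)-2-oxoethyl]phosphonate, CCOP(=O)(CC(=O)N(C)OC)OCC
Why: Horner–Wadsworth–Emmons olefination with the stabilised Weinreb amide phosphonate anion should give the E-enamide.

Step 8
Reactants: 8 4-geranyl-2-iodo-3,5-bis(methoxymethoxy)phenol; 11 (2E)-N-methoxy-3-[3-methoxy-4,5-bis(methoxymethoxy)phenyl]-N-methylprop-2-enamide
Product: 15 (2S)-6-geranyl-5,7-bis(methoxymethoxy)-2-[3-methoxy-4,5-bis(methoxymethoxy)phenyl]chroman-4-one, via dilithio phenoxide 12 (not isolated), via Weinreb adduct 13 (not isolated), via 2'-hydroxychalcone 14 (not isolated)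
Conditions: t-BuLi (3.0 equiv), THF, –78 °C; then 11, –78 → –40 °C; AcOH (2.0 equiv), → rt; aq. NaHCO3 wash, solvent switch to toluene (14 not purified); 1-[3,5-bis(trifluoromethyl)phenyl]-3-(9-deoxy-epi-quinidin-9-yl)thiourea (10 mol %), toluene, 0 °C
Reagents that add atoms: none
Why: Deprotonation of the phenol and iodine–lithium exchange give the C,O-dilithio species 12, whose aryl carbanion adds once to the carbonyl of Weinreb amide 11 to form the chelated adduct 13 (C4–C4a bond); acetic acid collapses 13 to the 2'-hydroxychalcone 14, in which the cinchona thiourea acts as a bifunctional catalyst (quinuclidine nitrogen as general base for O1–H, thiourea N–H groups on the enone carbonyl) and delivers O1 to C2, after which the enol tautomerises to the ketone (O1–C2 bond). The closest known reaction types are the Weinreb ketone synthesis with an ortho-lithiated phenoxide and the organocatalytic asymmetric intramolecular oxa-Michael addition (biomimetic chalcone-to-flavanone isomerisation). Ring C closes by 6-endo-trig attack of O1 on the enone β-carbon. The C2 stereocentre is set by the catalyst, which should shield one face of the hydrogen-bonded s-cis enone so that O1 adds to give the (S) configuration. The step needs carbonyl over conjugate addition (secured by the stable five-membered N-methoxy chelate), closure through O1 and not the oxygen on C5 (secured because the oxygens on C5 and C7 are MOM ethers and only the oxygen para to the geranyl group is free, which places the geranyl group at C6 and not C8), and kinetic enantiocontrol (helped by the 5-OMOM group, which twists the aroyl unit, speeds closure at low temperature and disfavours the racemising retro-Michael reaction).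

Step 9
Reactants: 15 (2S)-6-geranyl-5,7-bis(methoxymethoxy)-2-[3-methoxy-4,5-bis(methoxymethoxy)phenyl]chroman-4-one
Product: 16 (2S)-2-(3,4-dihydroxy-5-methoxyphenyl)-6-geranyl-5,7-dihydroxychroman-4-one (target)
Conditions: HCl (3 M aq.), MeOH/THF, rt → 40 °C
Reagents that add atoms: none
Why: Acid-catalysed solvolysis of the four aryl MOM acetals; dilute acid near room temperature should cleave the acetals faster than it adds the 5- or 7-hydroxyl across the geranyl alkene or opens ring C, so C2 should stay (S).

**Compound list**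

1 | phloroglucinol (benzene-1,3,5-triol) | Oc1cc(O)cc(O)c1 | starting material
2 | 5-(triisopropylsilyloxy)benzene-1,3-diol | CC(C)[Si](Oc1cc(O)cc(O)c1)(C(C)C)C(C)C | intermediate
3 | [3,5-bis(methoxymethoxy)phenoxy]triisopropylsilane | COCOc1cc(OCOC)cc(O[Si](C(C)C)(C(C)C)C(C)C)c1 | intermediate
4 | geranyl bromide, (2E)-1-bromo-3,7-dimethylocta-2,6-diene | BrC/C=C(\C)CCC=C(C)C | starting material
5 | [2,6-bis(methoxymethoxy)-4-(triisopropylsilyloxy)phenyl]lithium | [Li]c1c(OCOC)cc(O[Si](C(C)C)(C(C)C)C(C)C)cc1OCOC | intermediate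
6 | {4-[(2E)-3,7-dimethylocta-2,6-dien-1-yl]-3,5-bis(methoxymethoxy)phenoxy}triisopropylsilane | COCOc1cc(O[Si](C(C)C)(C(C)C)C(C)C)cc(OCOC)c1C/C=C(\C)CCC=C(C)C | intermediate
7 | 4-[(2E)-3,7-dimethylocta-2,6-dien-1-yl]-3,5-bis(methoxymethoxy)phenol | COCOc1cc(O)cc(OCOC)c1C/C=C(\C)CCC=C(C)C | intermediate
8 | 4-[(2E)-3,7-dimethylocta-2,6-dien-1-yl]-2-iodo-3,5-bis(methoxymethoxy)phenol | COCOc1cc(O)c(I)c(OCOC)c1C/C=C(\C)CCC=C(C)C | intermediate
9 | 3,4-dihydroxy-5-methoxybenzaldehyde | COc1cc(C=O)cc(O)c1O | starting material
10 | 3-methoxy-4,5-bis(methoxymethoxy)benzaldehyde | COCOc1cc(C=O)cc(OC)c1OCOC | intermediate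
11 | (2E)-N-methoxy-3-[3-methoxy-4,5-bis(methoxymethoxy)phenyl]-N-methylprop-2-enamide | COCOc1cc(/C=C/C(=O)N(C)OC)cc(OC)c1OCOC | intermediate
12 | lithium 4-geranyl-2-lithio-3,5-bis(methoxymethoxy)phenoxide (C,O-dilithio species of 8, E-alkene) | [Li]Oc1cc(OCOC)c(C/C=C(\C)CCC=C(C)C)c(OCOC)c1[Li] | intermediate
13 | dilithium salt of the tetrahedral N-methoxy-N-methyl hemiaminal from 12 and 11 (E,E; carbinol centre not defined) | [Li]OC(/C=C/c1cc(OC)c(OCOC)c(OCOC)c1)(N(C)OC)c1c(O[Li])cc(OCOC)c(C/C=C(\C)CCC=C(C)C)c1OCOC | intermediate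
14 | (2E)-1-{3-[(2E)-3,7-dimethylocta-2,6-dien-1-yl]-6-hydroxy-2,4-bis(methoxymethoxy)phenyl}-3-[3-methoxy-4,5-bis(methoxymethoxy)phenyl]prop-2-en-1-one | COCOc1cc(O)c(C(=O)/C=C/c2cc(OC)c(OCOC)c(OCOC)c2)c(OCOC)c1C/C=C(\C)CCC=C(C)C | intermediate
15 | (2S)-6-[(2E)-3,7-dimethylocta-2,6-dien-1-yl]-5,7-bis(methoxymethoxy)-2-[3-methoxy-4,5-bis(methoxymethoxy)phenyl]chroman-4-one | COc1cc([C@@H]2CC(=O)c3c(cc(OCOC)c(C/C=C(\C)CCC=C(C)C)c3OCOC)O2)cc(OCOC)c1OCOC | intermediate
16 | (2S)-2-(3,4-dihydroxy-5-methoxyphenyl)-6-[(2E)-3,7-dimethylocta-2,6-dien-1-yl]-5,7-dihydroxychroman-4-one | COc1cc([C@@H]2CC(=O)c3c(cc(O)c(C/C=C(\C)CCC=C(C)C)c3O)O2)cc(O)c1O | target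

**Step count.** Total: 9 steps. Longest linear sequence: 7 steps (1, 2, 3, 4, 5, 8, 9).

**Steps most likely to fail**

Step 8. The oxa-Michael closure may show weak enantiofacial discrimination, eroded further by reversible ring opening; conjugate instead of carbonyl addition of the aryllithium is a lesser concern. Fallback: from 8 and 11 the lithiation, acylation and acetic acid quench are run as before and chalcone 14 is isolated. Ring closure with NaOAc in EtOH at reflux should give racemic 6-geranyl-5,7-bis(methoxymethoxy)-2-[3-methoxy-4,5-bis(methoxymethoxy)phenyl]chroman-4-one F1. Kinetic resolution by Noyori–Ikariya asymmetric transfer hydrogenation with RuCl[(R,R)-TsDPEN](p-cymene) in HCO2H/Et3N is expected to reduce the (2R)-enantiomer to (2R,4R)-6-geranyl-5,7-bis(methoxymethoxy)-2-[3-methoxy-4,5-bis(methoxymethoxy)phenyl]chroman-4-ol F2. The unreduced (2S)-ketone is 15, where the route is rejoined; the isolated trisubstituted alkenes are inert to transfer hydrogenation.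

Step 5. Electrophilic iodine may attack the electron-rich geranyl alkenes, or the ring may be iodinated twice. Fallback: from 6, MOM-directed ortho-lithiation (s-BuLi, TMEDA, THF, –78 °C) at the ring C–H between the OMOM and OTIPS groups, followed by an I2 quench at –78 °C, reverses the polarity so that the aryl anion and not an alkene consumes the halogen. This should give [4-geranyl-2-iodo-3,5-bis(methoxymethoxy)phenoxy]triisopropylsilane F3. TBAF/AcOH in THF then removes the silyl group and the route is rejoined at 8.

Step 9. Acid may cyclise the geranyl chain onto the liberated 5- or 7-hydroxyl, or open ring C with loss of the C2 configuration. Fallback: from 15, TESOTf/2,2'-bipyridyl in MeCN (0 °C → rt) is a non-acidic trans-silylation that should convert each aryl MOM ether into an aryl triethylsilyl ether. This would give (2S)-6-geranyl-2-[3-methoxy-4,5-bis(triethylsilyloxy)phenyl]-5,7-bis(triethylsilyloxy)chroman-4-one F4. TBAF buffered with AcOH in THF at 0 °C then cleaves the four Si–O bonds under near-neutral conditions and delivers 16.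

Further compounds
F1 | step 8 | racemic 6-[(2E)-3,7-dimethylocta-2,6-dien-1-yl]-5,7-bis(methoxymethoxy)-2-[3-methoxy-4,5-bis(methoxymethoxy)phenyl]chroman-4-one | COc1cc(C2CC(=O)c3c(cc(OCOC)c(C/C=C(\C)CCC=C(C)C)c3OCOC)O2)cc(OCOC)c1OCOC
F2 | step 8 | (2R,4R)-6-[(2E)-3,7-dimethylocta-2,6-dien-1-yl]-5,7-bis(methoxymethoxy)-2-[3-methoxy-4,5-bis(methoxymethoxy)phenyl]chroman-4-ol | COc1cc([C@H]2C[C@@H](O)c3c(cc(OCOC)c(C/C=C(\C)CCC=C(C)C)c3OCOC)O2)cc(OCOC)c1OCOC
F3 | step 5 | {4-[(2E)-3,7-dimethylocta-2,6-dien-1-yl]-2-iodo-3,5-bis(methoxymethoxy)phenoxy}triisopropylsilane | COCOc1cc(O[Si](C(C)C)(C(C)C)C(C)C)c(I)c(OCOC)c1C/C=C(\C)CCC=C(C)C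
F4 | step 9 | (2S)-6-[(2E)-3,7-dimethylocta-2,6-dien-1-yl]-2-[3-methoxy-4,5-bis(triethylsilyloxy)phenyl]-5,7-bis(triethylsilyloxy)chroman-4-one | COc1cc([C@@H]2CC(=O)c3c(cc(O[Si](CC)(CC)CC)c(C/C=C(\C)CCC=C(C)C)c3O[Si](CC)(CC)CC)O2)cc(O[Si](CC)(CC)CC)c1O[Si](CC)(CC)CC
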